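The synthesis rests on cutting the O2–C3 bond of the 1,2-dioxane. Ring carbon C3 carries a peroxide oxygen and a CH2CO2H arm, the exact pattern left when an oxygen nucleophile opens a β-lactone at C4 with alkyl–oxygen cleavage. The precursor is therefore an enantiopure (R)-4-alkyloxetan-2-one whose chain carries, on its third carbon from C4, an α-methoxy hydroperoxide made by ozonolysis in methanol. Base then closes the dioxane, inverts that carbon to (S) and liberates the free acid in one operation. The peroxyketal carbon C6 is afterwards equilibrated to the axial-methoxy (R) epimer, and the enynone chain is added last by Sonogashira coupling.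

Key step: step 8

Remark: dioxane atoms are numbered O1, O2, C3 (CH), C4, C5, C6 (peroxyketal). The aluminium triamine catalyst of step 6 is assumed to show its usual sense of induction with unbranched aldehydes, so the D-valinol-derived (R,R) ligand is specified for the (R)-lactone; the L-valinol-derived antipode would be taken if the sense proved opposite.

Step 1
Reactants: 1 5-chloropent-1-yne
Product: 3 (5-chloropent-1-yn-1-yl)trimethylsilane, via lithium acetylide 2 (not isolated)
Conditions: n-BuLi (1.05 equiv), THF, −78 °C; TMSCl (1.1 equiv), −78 °C → rt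
Reagents that add atoms: chlorotrimethylsilane, C[Si](C)(C)Cl
Why: Deprotonation of the terminal alkyne and C-silylation of the lithium acetylide is a standard alkyne protection, and the primary chloride does not react with the acetylide at −78 °C.

Step 2
Reactants: 3 (5-chloropent-1-yn-1-yl)trimethylsilane; 4 propargyl alcohol
Product: 7 2-methylidene-7-(trimethylsilyl)hept-6-yn-1-ol, via Grignard reagent 5 (not isolated), via alkenylmagnesium alkoxide 6 (not isolated)
Conditions: Mg, I2 (cat.), THF, reflux; then 4 (0.45 equiv), CuI (10 mol%), THF/Et2O, −10 °C → rt; aq. NH4Cl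
Reagents that add atoms: none
Why: Grignard formation followed by copper-catalysed carbomagnesiation of propargyl alcohol: the first equivalent of 5 forms the magnesium alkoxide, which directs anti addition of the second with the alkyl group going to the internal alkyne carbon, and protonation of chelate 6 gives the 2-substituted allylic alcohol.

Step 3
Reactants: 7 2-methylidene-7-(trimethylsilyl)hept-6-yn-1-ol
Product: 8 2-methylidenehept-6-yn-1-ol
Conditions: K2CO3 (0.2 equiv), MeOH, rt
Reagents that add atoms: none
Why: Methoxide-catalysed protodesilylation of the alkynylsilane frees the terminal alkyne before any base-sensitive group is present.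

Step 4
Reactants: 8 2-methylidenehept-6-yn-1-ol; 9 triethyl orthoacetate
Product: 12 ethyl 4-methylidenenon-8-ynoate, via mixed orthoester 10 (not isolated), via ketene acetal 11 (not isolated)
Conditions: 9 (5 equiv), EtCO2H (5 mol%), 140 °C, EtOH distilled off
Reagents that add atoms: none
Why: Johnson–Claisen rearrangement: acid-catalysed exchange gives the mixed orthoester and then the ketene acetal, whose [3,3]-sigmatropic shift delivers the γ,δ-unsaturated ester carrying the 1,1-disubstituted alkene needed for step 7.

Step 5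
Reactants: 12 ethyl 4-methylidenenon-8-ynoate
Product: 14 4-methylidenenon-8-ynal, via aluminium hemiacetal 13 (not isolated)
Conditions: i-Bu2AlH (1.1 equiv), CH2Cl2, −78 °C; MeOH, then aq. potassium sodium tartrate
Reagents that add atoms: none
Why: Partial ester reduction with i-Bu2AlH stops at the tetrahedral aluminium hemiacetal at −78 °C, which releases the aldehyde only on work-up; alkyne and alkene are not hydroaluminated at this temperature.

Step 6
Reactants: 14 4-methylidenenon-8-ynal; 15 acetyl bromide
Product: 17 (R)-4-(3-methylideneoct-7-yn-1-yl)oxetan-2-one, via ketene 16 (not isolated)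
Conditions: [(R,R)-BnN(CH2CH(i-Pr)NTf)2]AlMe (10 mol%), 15 (1.9 equiv), i-Pr2NEt (1.7 equiv), CH2Cl2, −50 °C
Reagents that add atoms: none
Why: Catalytic asymmetric acyl halide–aldehyde cyclocondensation (formal ketene–aldehyde [2+2]): ketene made from 15 and the amine adds to the aldehyde bound to the chiral aluminium triamine complex, which shields one carbonyl face and so sets lactone C4 as (R); unbranched enolisable aldehydes are good substrates, and the enantiomeric purity is checked at this stage.

Step 7
Reactants: 17 (R)-4-(3-methylideneoct-7-yn-1-yl)oxetan-2-one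
Product: 20 (4R)-4-(3-hydroperoxy-3-methoxyoct-7-yn-1-yl)oxetan-2-one as both epimers at the ketal carbon, via primary ozonide 18 (not isolated), via carbonyl oxide 19 (not isolated)
Conditions: O3 (1.0 equiv, Sudan Red 7B end point), CH2Cl2/MeOH 4:1, −78 °C; N2 purge; concentrate below 0 °C, no reductant
Reagents that add atoms: ozone, [O-][O+]=O; methanol, CO
Why: Criegee ozonolysis of the 1,1-disubstituted alkene splits the primary ozonide into formaldehyde and the more substituted ketone oxide, which methanol traps as the α-methoxy hydroperoxide; the terminal alkyne reacts far more slowly with ozone, the β-lactone is inert to neutral methanol at −78 °C, and the new ketal centre forms unselectively, which is corrected in step 9.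

Step 8
Reactants: 20 (4R)-4-(3-hydroperoxy-3-methoxyoct-7-yn-1-yl)oxetan-2-one
Product: 23 2-[(3S)-6-methoxy-6-(pent-4-yn-1-yl)-1,2-dioxan-3-yl]acetic acid as both C6 epimers, via potassium peroxide salt 21 (not isolated), via potassium carboxylate 22 (not isolated)
Conditions: KOt-Bu (1.0 equiv, added slowly), 18-crown-6 (1.0 equiv), THF (0.01 M), −78 °C → rt; then cold dilute HCl to pH 3
Reagents that add atoms: none
Why: Proposed new method: tert-butoxide removes only the hydroperoxide proton, and the terminal peroxide oxygen, an α-effect nucleophile held on the third chain carbon, attacks lactone C4 from the face opposite the ring C4–O bond, so the strained oxetanone opens by alkyl–oxygen cleavage with the carboxylate of the future acetic acid arm as leaving group. The closest known reaction types are the intramolecular opening of epoxides and oxetanes by tethered hydroperoxides to give 1,2-dioxolanes and 1,2-dioxanes, and the SN2 opening of 4-alkyl-β-lactones at C4 by azide or thiolate. The 1,2-dioxane closes in the 6-exo-tet mode. The ring stereocentre C3 is set as (S) by inversion of the (R)-lactone carbon, that is by substrate stereospecificity, whereas C6 is not controlled here. The step needs alkyl–oxygen over acyl–oxygen attack and substitution over elimination: intramolecular acyl attack would require an eight-membered peroxylactone, intermolecular acyl attack is held back by high dilution, and the four-membered ring keeps the α C–H bonds poorly aligned with the C4–O bond so that β-elimination is slow.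

Step 9
Reactants: 23 2-[(3S)-6-methoxy-6-(pent-4-yn-1-yl)-1,2-dioxan-3-yl]acetic acid as both C6 epimers
Product: 25 2-[(3S,6R)-6-methoxy-6-(pent-4-yn-1-yl)-1,2-dioxan-3-yl]acetic acid, via peroxycarbenium ion 24 (not isolated)
Conditions: CSA (10 mol%), MeOH (5 equiv), CH2Cl2, 0 °C → rt
Reagents that add atoms: methanol, CO
Why: Acid-catalysed ketal exchange (anomerisation) through the cyclic peroxycarbenium ion equilibrates C6 only, and the thermodynamic epimer, with methoxy axial (anomeric effect) and both carbon substituents equatorial, is the (6R) isomer once C3 is fixed as (S); methanol is limited to a few equivalents in an aprotic solvent to hold back Fischer esterification of the acid.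

Step 10
Reactants: 26 dec-9-en-1-ol
Product: 27 10-hydroxydecan-2-one
Conditions: PdCl2 (10 mol%), CuCl (1.0 equiv), O2 (1 atm), DMF/H2O 7:1, rt
Reagents that add atoms: water, O
Why: Tsuji–Wacker oxidation: Markovnikov hydroxypalladation of the terminal alkene and β-hydride elimination give the methyl ketone while CuCl/O2 reoxidises palladium, and the remote primary alcohol is tolerated.

Step 11
Reactants: 27 10-hydroxydecan-2-one
Product: 28 9-oxodecanal
Conditions: TEMPO (10 mol%), PhI(OAc)2 (1.1 equiv), CH2Cl2, rt
Reagents that add atoms: none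
Why: TEMPO (oxoammonium) oxidation of the primary alcohol with PhI(OAc)2 as terminal oxidant stops at the aldehyde under anhydrous conditions and leaves the ketone alone.

Step 12
Reactants: 28 9-oxodecanal; 29 iodoform
Product: 31 (E)-11-iodoundec-10-en-2-one, via dichromium carbenoid 30 (not isolated)
Conditions: CrCl2 (6 equiv), 29 (2 equiv), dioxane/THF 6:1, 0 °C → rt
Reagents that add atoms: none
Why: Takai olefination: the geminal dichromium carbenoid formed from iodoform and divalent chromium adds to the aldehyde and eliminates to the (E)-vinyl iodide, while the methyl ketone is spared because ketones react much more slowly.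

Step 13
Reactants: 25 2-[(3S,6R)-6-methoxy-6-(pent-4-yn-1-yl)-1,2-dioxan-3-yl]acetic acid; 31 (E)-11-iodoundec-10-en-2-one
Product: 32 2-[(3S,6R)-6-methoxy-6-[(6E)-15-oxohexadec-6-en-4-yn-1-yl]-1,2-dioxan-3-yl]acetic acid
Conditions: PdCl2(PPh3)2 (5 mol%), CuI (10 mol%), i-Pr2NH (5 equiv), degassed THF, rt
Reagents that add atoms: none
Why: Sonogashira coupling joins the terminal alkyne to the (E)-vinyl iodide at room temperature with retention of alkene geometry; excess amine carries the acid as its ammonium carboxylate, peroxyketal 1,2-dioxanes are known to survive zerovalent palladium couplings, and no stereocentre is involved.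

Compound list
1 | 5-chloropent-1-yne | C#CCCCCl | starting material
2 | (5-chloropent-1-yn-1-yl)lithium | [Li]C#CCCCCl | intermediate
3 | (5-chloropent-1-yn-1-yl)trimethylsilane | C[Si](C)(C)C#CCCCCl | intermediate
4 | propargyl alcohol | C#CCO | starting material
5 | [5-(trimethylsilyl)pent-4-yn-1-yl]magnesium chloride | C[Si](C)(C)C#CCCC[Mg]Cl | intermediate
6 | chloromagnesium (2Z)-3-(chloromagnesio)-2-[5-(trimethylsilyl)pent-4-yn-1-yl]prop-2-en-1-olate | Cl[Mg]/C=C(/CCCC#C[Si](C)(C)C)CO[Mg]Cl | intermediate
7 | 2-methylidene-7-(trimethylsilyl)hept-6-yn-1-ol | C[Si](C)(C)C#CCCCC(=C)CO | intermediate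
8 | 2-methylidenehept-6-yn-1-ol | C#CCCCC(=C)CO | intermediate
9 | triethyl orthoacetate | CCOC(C)(OCC)OCC | starting material
10 | 2-[(1,1-diethoxyethoxy)methyl]hept-1-en-6-yne | CCOC(C)(OCC)OCC(=C)CCCC#C | intermediate
11 | 2-{[(1-ethoxyethenyl)oxy]methyl}hept-1-en-6-yne | C=C(OCC)OCC(=C)CCCC#C | intermediate
12 | ethyl 4-methylidenenon-8-ynoate | CCOC(=O)CCC(=C)CCCC#C | intermediate
13 | [(1-ethoxy-4-methylidenenon-8-yn-1-yl)oxy]bis(2-methylpropyl)alumane | CCOC(CCC(=C)CCCC#C)O[Al](CC(C)C)CC(C)C | intermediate
14 | 4-methylidenenon-8-ynal | C#CCCCC(=C)CCC=O | intermediate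
15 | acetyl bromide | CC(=O)Br | starting material
16 | ketene | C=C=O | intermediate
17 | (R)-4-(3-methylideneoct-7-yn-1-yl)oxetan-2-one | O=C1C[C@@H](CCC(=C)CCCC#C)O1 | intermediate
18 | (4R)-4-{2-[4-(pent-4-yn-1-yl)-1,2,3-trioxolan-4-yl]ethyl}oxetan-2-one | O=C1C[C@@H](CCC2(CCCC#C)COOO2)O1 | intermediate
19 | carbonyl oxide of (4R)-4-(3-oxooct-7-yn-1-yl)oxetan-2-one | O=C1C[C@@H](CCC(=[O+][O-])CCCC#C)O1 | intermediate
20 | (4R)-4-(3-hydroperoxy-3-methoxyoct-7-yn-1-yl)oxetan-2-one, both epimers at the ketal carbon | O=C1C[C@@H](CCC(OC)(OO)CCCC#C)O1 | intermediate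
21 | potassium salt of hydroperoxide 20 | [K+].[O-]OC(OC)(CCCC#C)CC[C@@H]1CC(=O)O1 | intermediate
22 | potassium 2-[(3S)-6-methoxy-6-(pent-4-yn-1-yl)-1,2-dioxan-3-yl]acetate | COC1(CCCC#C)CC[C@@H](CC(=O)[O-])OO1.[K+] | intermediate
23 | 2-[(3S)-6-methoxy-6-(pent-4-yn-1-yl)-1,2-dioxan-3-yl]acetic acid, both C6 epimers | COC1(CCCC#C)CC[C@@H](CC(=O)O)OO1 | intermediate
24 | (3S)-3-(carboxymethyl)-6-(pent-4-yn-1-yl)-4,5-dihydro-3H-1,2-dioxin-1-ium | C#CCCCC1=[O+]O[C@H](CC(=O)O)CC1 | intermediate
25 | 2-[(3S,6R)-6-methoxy-6-(pent-4-yn-1-yl)-1,2-dioxan-3-yl]acetic acid | CO[C@@]1(CCCC#C)CC[C@@H](CC(=O)O)OO1 | intermediate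
26 | dec-9-en-1-ol | C=CCCCCCCCCO | starting material
27 | 10-hydroxydecan-2-one | CC(=O)CCCCCCCCO | intermediate
28 | 9-oxodecanal | CC(=O)CCCCCCCC=O | intermediate
29 | iodoform | IC(I)I | starting material
30 | (iodomethanediyl)bis(dichlorochromium) | IC([Cr](Cl)Cl)[Cr](Cl)Cl | intermediate
31 | (E)-11-iodoundec-10-en-2-one | CC(=O)CCCCCCC/C=C/I | intermediate
32 | 2-[(3S,6R)-6-methoxy-6-[(6E)-15-oxohexadec-6-en-4-yn-1-yl]-1,2-dioxan-3-yl]acetic acid | CO[C@@]1(CCCC#C/C=C/CCCCCCCC(C)=O)CC[C@@H](CC(=O)O)OO1 | target

Total step count: 13 (steps 1–9 to acid 25, steps 10–12 to vinyl iodide 31, step 13 coupling).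
Longest linear sequence: 10 steps (steps 1–9, then step 13).

Steps most likely to fail

1. Step 8 (proposed new method). The peroxide anion may attack the acyl carbon of a second molecule and give oligomeric peresters, the lactone may eliminate to the unsaturated carboxylate, or closure at the secondary carbon may simply be too slow. The fallback uses known chemistry: intramolecular alkylation of a hydroperoxy ketal by a secondary sulfonate. It sets out from 17 and returns at 23.
   - Lactone 17 is reduced with LiAlH4 (THF, 0 °C) to (3R)-6-methylideneundec-10-yne-1,3-diol F1.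
   - The primary hydroxyl is silylated (TBSCl, imidazole, CH2Cl2, −20 °C) to (3R)-1-[(tert-butyldimethylsilyl)oxy]-6-methylideneundec-10-yn-3-ol F2.
   - Mesylation (MsCl, Et3N, CH2Cl2, 0 °C) gives (3R)-1-[(tert-butyldimethylsilyl)oxy]-6-methylideneundec-10-yn-3-yl methanesulfonate F3.
   - Ozonolysis in CH2Cl2/MeOH at −78 °C gives (3R)-1-[(tert-butyldimethylsilyl)oxy]-6-hydroperoxy-6-methoxyundec-10-yn-3-yl methanesulfonate F4.
   - KOt-Bu/18-crown-6 in THF closes the ring with inversion to tert-butyl{2-[(3S)-6-methoxy-6-(pent-4-yn-1-yl)-1,2-dioxan-3-yl]ethoxy}dimethylsilane F5.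
   - HF·pyridine in THF removes the silyl group to give 2-[(3S)-6-methoxy-6-(pent-4-yn-1-yl)-1,2-dioxan-3-yl]ethan-1-ol F6.
   - TEMPO (cat.)/PhI(OAc)2 in MeCN/H2O oxidises the primary alcohol to acid 23, with no carbonyl next to the sulfonate at any point to invite elimination.

2. Step 9. Fischer esterification of the free acid may compete with ketal exchange, or the peroxycarbenium ion may fragment before the epimers converge. The fallback masks the acid and sets out from 23, returning at the target 32.
   - Acid 23 is methylated (Me3SiCHN2, MeOH/toluene, 0 °C) to methyl 2-[(3S)-6-methoxy-6-(pent-4-yn-1-yl)-1,2-dioxan-3-yl]acetate F7.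
   - Equilibration in neat methanol with TsOH at rt, where esterification is no longer a side reaction, should give methyl 2-[(3S,6R)-6-methoxy-6-(pent-4-yn-1-yl)-1,2-dioxan-3-yl]acetate F8.
   - Sonogashira coupling with 31 under the step 13 conditions gives methyl 2-[(3S,6R)-6-methoxy-6-[(6E)-15-oxohexadec-6-en-4-yn-1-yl]-1,2-dioxan-3-yl]acetate F9.
   - LiOH in THF/H2O at 0 °C hydrolyses the ester to 32.

3. Step 13. Low-valent palladium or phosphine may reduce the O–O bond, the alkyne may homocouple oxidatively, or the carboxylate may stall the copper cycle. The fallback moves the coupling ahead of peroxide formation; it sets out from 17 and returns at 32.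
   - Lactone 17 is coupled with 31 (PdCl2(PPh3)2, CuI, i-Pr2NEt, THF, rt) to (4R)-4-[(9E)-3-methylidene-18-oxononadec-9-en-7-yn-1-yl]oxetan-2-one F10.
   - One equivalent of ozone in CH2Cl2/MeOH at −78 °C, aimed at the isolated, more electron-rich 1,1-disubstituted alkene over the conjugated enyne alkene, gives (4R)-4-[(9E)-3-hydroperoxy-3-methoxy-18-oxononadec-9-en-7-yn-1-yl]oxetan-2-one F11.
   - The step 8 conditions give 2-[(3S)-6-methoxy-6-[(6E)-15-oxohexadec-6-en-4-yn-1-yl]-1,2-dioxan-3-yl]acetic acid F12 as C6 epimers.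
   - The step 9 conditions then converge F12 on 32.

Further compounds
F1 | step 8 | (3R)-6-methylideneundec-10-yne-1,3-diol | OCC[C@@H](CCC(=C)CCCC#C)O
F2 | step 8 | (3R)-1-[(tert-butyldimethylsilyl)oxy]-6-methylideneundec-10-yn-3-ol | CC(C)(C)[Si](C)(C)OCC[C@@H](CCC(=C)CCCC#C)O
F3 | step 8 | (3R)-1-[(tert-butyldimethylsilyl)oxy]-6-methylideneundec-10-yn-3-yl methanesulfonate | CC(C)(C)[Si](C)(C)OCC[C@@H](CCC(=C)CCCC#C)OS(C)(=O)=O
F4 | step 8 | (3R)-1-[(tert-butyldimethylsilyl)oxy]-6-hydroperoxy-6-methoxyundec-10-yn-3-yl methanesulfonate | CC(C)(C)[Si](C)(C)OCC[C@@H](CCC(OC)(OO)CCCC#C)OS(C)(=O)=O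
F5 | step 8 | tert-butyl{2-[(3S)-6-methoxy-6-(pent-4-yn-1-yl)-1,2-dioxan-3-yl]ethoxy}dimethylsilane | COC1(CCCC#C)CC[C@@H](CCO[Si](C)(C)C(C)(C)C)OO1
F6 | step 8 | 2-[(3S)-6-methoxy-6-(pent-4-yn-1-yl)-1,2-dioxan-3-yl]ethan-1-ol | COC1(CCCC#C)CC[C@@H](CCO)OO1
F7 | step 9 | methyl 2-[(3S)-6-methoxy-6-(pent-4-yn-1-yl)-1,2-dioxan-3-yl]acetate | COC1(CCCC#C)CC[C@@H](CC(=O)OC)OO1
F8 | step 9 | methyl 2-[(3S,6R)-6-methoxy-6-(pent-4-yn-1-yl)-1,2-dioxan-3-yl]acetate | CO[C@@]1(CCCC#C)CC[C@@H](CC(=O)OC)OO1
F9 | step 9 | methyl 2-[(3S,6R)-6-methoxy-6-[(6E)-15-oxohexadec-6-en-4-yn-1-yl]-1,2-dioxan-3-yl]acetate | CO[C@@]1(CCCC#C/C=C/CCCCCCCC(C)=O)CC[C@@H](CC(=O)OC)OO1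
F10 | step 13 | (4R)-4-[(9E)-3-methylidene-18-oxononadec-9-en-7-yn-1-yl]oxetan-2-one | O=C1C[C@@H](CCC(=C)CCCC#C/C=C/CCCCCCCC(C)=O)O1
F11 | step 13 | (4R)-4-[(9E)-3-hydroperoxy-3-methoxy-18-oxononadec-9-en-7-yn-1-yl]oxetan-2-one | O=C1C[C@@H](CCC(OC)(OO)CCCC#C/C=C/CCCCCCCC(C)=O)O1
F12 | step 13 | 2-[(3S)-6-methoxy-6-[(6E)-15-oxohexadec-6-en-4-yn-1-yl]-1,2-dioxan-3-yl]acetic acid | COC1(CCCC#C/C=C/CCCCCCCC(C)=O)CC[C@@H](CC(=O)O)OO1
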